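The earlier runs and the new flask are simulated for substances that don't exist; noise was put on by code.

A closed, stirred vessel holds L, Q, G and X. The north-west flask is the very one asked about, and the south-west flask differs from it in Q.

in all of them: L 0.050 M; G 1.05 equiv
- north-west: Q 1.5 equiv; X 0.050 M; the very flask that is asked about, followed so far
- south-west: Q 1 equiv; X 0.050 M; run made earlier
- flask: Q 1.50 equiv; X 0.0500 M; time 30 h

- north-west (time / h: D / %, J / %): 1.33: 19.0, 66.9; 4.00: 19.8, 66.3; 8.00: 20.1, 67.8; 10.0: 20.0, 66.1; 15.0: 17.9, 68.1
- south-west (time / h: D / %, J / %): 1.00: 13.9, 78.8; 2.00: 13.4, 77.2; 3.00: 15.8, 76.2; 6.00: 14.2, 76.1; 12.0: 13.2, 77.6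

(readings scatter by 1 percentage point)

- the numbers in the tables scatter by 1 percentage point (one standard deviation)
- the reaction counts as stopped when no species that holds the L changes by six tenths of a point or more over the second half of the time

1. why nothing more happens at 30 h, or that something still does (it is still moving / all of L has reacted / G has run out first / Q has run out first / forward and back rates have come level)
2. D at 30 h, in percent of the L charged
3. J at 30 h, in percent of the L charged

Both runs lie flat from their first reading, so ask what ended them. Count G, supposing that a J has taken one G and a D 2. Let j and d be fractions of the L charged and g the equivalents of G. The north-west means are: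

d = 19.4%, j = 67.0%

β = (j + 2d)/g = 1.01

This β, the G accounted for over the G charged, lies within the scatter of one, so the count finds no G for a further step, although 13.6% of L is unaccounted for. Commit to a stop by G, with these means standing at 30 h.

Is one number enough? The south-west run, with less Q, gives:

d = 14.1%, β = 1.00

So β stays near one in both runs while d moves from 14.1% to 19.4%: β points to the stop, but the split between J and D has to be read from each run.

The forecast says G has run out first, with D 19.3% and J 66.9%, on the same count, “matching the 105% of G charged”.

The flask gives G has run out first, with D 18.7% and J 67.6%.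

    L + G → J (k = 0.930 M⁻¹ s⁻¹)
    G + Q → E (k = 0.0650 M⁻¹ s⁻¹)
    J + E → D (k = 0.0170 M⁻¹ s⁻¹)
    Q + X → Z (k = 0.0130 M⁻¹ s⁻¹)

G is the limiting reagent in the asked flask: 0% of it is left at 30.0 h, beside 21% of the Q and 14% of the L, and β comes to 1.00. The consumption of G holds D down: the run without it gives D 100%, against 18.7%. Carry 1.01 to a neighbour flask charged with 0.420 equiv of G: its D of 4.73% puts J at 33.0%, and that flask holds J 32.5%.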